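**Retrosynthetic overview**

1. The epoxide comes last: peracid epoxidation of the 1(10)-E alkene, after the C8 hydroxyl has been acylated with isovaleryl chloride.
2. The ten-membered ring is closed at C7–C8: divalent chromium metalates a 3-(bromomethyl)butenolide, whose β-carbon C7 then attacks the tethered C8 aldehyde. This sets C7 and C8 and unveils the α-methylene lactone.
3. The butenolide (first ring) comes from ring-closing metathesis of the 2-(bromomethyl)acrylate of the C6 carbinol; C6 is set by a ligand-controlled Ni/Cr coupling of a Z-vinyl iodide with acrolein.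
4. The Z-C4=C5 vinyl iodide comes from copper-catalysed anti-carbomagnesiation and iodination of a C3 propargylic alcohol; C3 is set by asymmetric alkynylation.
5. The E-C1=C10 unit comes from zirconium-catalysed carboalumination of a silyloxybutyne and opening of ethylene oxide. Ring order: butenolide, then ten-membered carbocycle, then epoxide.

Assumption: atoms are named by germacrane numbering (C12 lactone carbonyl, C13 exocyclic methylene, C14 methyl on C10, C15 methyl on C4); the target is read as (1R,3S,6R,7R,8S,10R) with a 4Z alkene; in steps 3 and 6 the ligand antipode is the one that gives the configuration stated.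

**Route**

Step 1
Reactants: 1 tert-butyl(but-3-yn-1-yloxy)dimethylsilane; 2 ethylene oxide
Product: 5 (E)-6-[(tert-butyldimethylsilyl)oxy]-4-methylhex-3-en-1-ol, via alkenyl(dimethyl)alane 3 (not isolated), via lithium butyl alanate 4 (not isolated)
Conditions: Me3Al, Cp2ZrCl2 (0.25 eq), CH2Cl2, 0 °C to rt; evaporate; n-BuLi, THF/hexane, −78 °C; then 2, −78 to 0 °C
Reagents that add atoms: trimethylaluminium, C[Al](C)C
Why: Negishi zirconium-catalysed carboalumination adds Me and Al syn across the terminal alkyne with Me on the internal carbon, and the ate complex opens ethylene oxide with retention at the alkenyl carbon, so the E-trisubstituted C1=C10 alkene is fixed (no stereocentre is formed).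

Step 2
Reactants: 5 (E)-6-[(tert-butyldimethylsilyl)oxy]-4-methylhex-3-en-1-ol
Product: 6 (E)-6-[(tert-butyldimethylsilyl)oxy]-4-methylhex-3-enal
Conditions: Dess–Martin periodinane, NaHCO3, CH2Cl2, 0 °C; used crude
Reagents that add atoms: none
Why: Buffered Dess–Martin oxidation gives the β,γ-unsaturated aldehyde under non-basic conditions, so the alkene does not move into conjugation.

Step 3
Reactants: 6 (E)-6-[(tert-butyldimethylsilyl)oxy]-4-methylhex-3-enal; 7 ethynyltrimethylsilane
Product: 9 (3S,5E)-8-[(tert-butyldimethylsilyl)oxy]-6-methyloct-5-en-1-yn-3-ol, via silylalkynol 8 (not isolated)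
Conditions: Me2Zn (3 eq), ProPhenol (20 mol %, antipode giving 3S), Ph3PO (40 mol %), toluene, 4 °C; then K2CO3, MeOH, rt
Reagents that add atoms: none
Why: Trost zinc–ProPhenol asymmetric alkynylation delivers the zinc acetylide to the Re face of the aldehyde inside the chiral dinuclear zinc pocket and so sets C3 (S) without an amine base that would isomerise the aldehyde, and methanolysis then removes the C-silyl group.

Step 4
Reactants: 9 (3S,5E)-8-[(tert-butyldimethylsilyl)oxy]-6-methyloct-5-en-1-yn-3-ol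
Product: 11 (1Z,3S,5E)-8-[(tert-butyldimethylsilyl)oxy]-1-iodo-2,6-dimethylocta-1,5-dien-3-ol, via alkenylmagnesium alkoxide 10 (not isolated)
Conditions: MeMgBr (3.5 eq), CuI (10 mol %), THF, −10 °C to rt; then I2 (to persistent colour), −78 °C; immediate Na2S2O3 quench
Reagents that add atoms: methylmagnesium bromide, C[Mg]Br; iodine, II
Why: Duboudin copper-catalysed carbomagnesiation of the propargylic alkoxide adds Me to C4 and Mg to C5 anti through a five-membered chelate, and iodinolysis with retention gives the vinyl iodide with iodine cis to C3, which is the 4Z geometry of the target.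

Step 5
Reactants: 11 (1Z,3S,5E)-8-[(tert-butyldimethylsilyl)oxy]-1-iodo-2,6-dimethylocta-1,5-dien-3-ol
Product: 12 (1Z,3S,5E)-8-[(tert-butyldimethylsilyl)oxy]-1-iodo-2,6-dimethylocta-1,5-dien-3-yl acetate
Conditions: Ac2O, pyridine, DMAP (cat.), CH2Cl2, 0 °C
Reagents that add atoms: acetic anhydride, CC(=O)OC(C)=O
Why: Standard DMAP-catalysed acylation installs the C3 acetate of the target early, where it also protects the hydroxyl through every later step, without touching the stereocentre.

Step 6
Reactants: 12 (1Z,3S,5E)-8-[(tert-butyldimethylsilyl)oxy]-1-iodo-2,6-dimethylocta-1,5-dien-3-yl acetate; 13 acrolein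
Product: 14 (3S,4Z,6S,8E)-11-[(tert-butyldimethylsilyl)oxy]-3-hydroxy-5,9-dimethylundeca-1,4,8-trien-6-yl acetate
Conditions: CrCl2 (10 mol %), Kishi oxazoline sulfonamide ligand (11 mol %, antipode giving the 3S carbinol), proton sponge (11 mol %), NiCl2(2,9-dimethyl-1,10-phenanthroline) (2 mol %), Mn powder, Cp2ZrCl2, LiCl, MeCN, rt
Reagents that add atoms: none
Why: Catalytic asymmetric Nozaki–Hiyama–Kishi coupling activates the C–I bond at nickel with retention of the Z geometry, and the ligand-bound alkenylchromium adds 1,2 to acrolein under ligand control (C3 is too remote to interfere) to set the C6 carbinol, with acetate and silyl ether tolerated.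

Step 7
Reactants: 14 (3S,4Z,6S,8E)-11-[(tert-butyldimethylsilyl)oxy]-3-hydroxy-5,9-dimethylundeca-1,4,8-trien-6-yl acetate; 15 2-(bromomethyl)acrylic acid
Product: 16 (3S,4Z,6S,8E)-6-acetoxy-11-[(tert-butyldimethylsilyl)oxy]-5,9-dimethylundeca-1,4,8-trien-3-yl 2-(bromomethyl)acrylate
Conditions: DCC, DMAP (5 mol %), CH2Cl2, −10 °C
Reagents that add atoms: none
Why: Steglich esterification acylates the doubly allylic alcohol on oxygen with retention at C6, and the low temperature and small DMAP charge limit attack on the allylic bromide.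

Step 8
Reactants: 16 (3S,4Z,6S,8E)-6-acetoxy-11-[(tert-butyldimethylsilyl)oxy]-5,9-dimethylundeca-1,4,8-trien-3-yl 2-(bromomethyl)acrylate
Product: 17 (1Z,3S,5E)-1-[(2R)-4-(bromomethyl)-5-oxo-2,5-dihydrofuran-2-yl]-8-[(tert-butyldimethylsilyl)oxy]-2,6-dimethylocta-1,5-dien-3-yl acetate
Conditions: second-generation Grubbs catalyst RuCl2(=CHPh)(H2IMes)(PCy3) (10 mol %), toluene, 80 °C, 5 mM
Reagents that add atoms: none
Why: Ring-closing metathesis starts at the only monosubstituted alkene (the C7 vinyl group) and closes onto the acrylate methylene to give the five-membered butenolide with loss of ethylene, while the trisubstituted alkenes and the C6 stereocentre are untouched.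

Step 9
Reactants: 17 (1Z,3S,5E)-1-[(2R)-4-(bromomethyl)-5-oxo-2,5-dihydrofuran-2-yl]-8-[(tert-butyldimethylsilyl)oxy]-2,6-dimethylocta-1,5-dien-3-yl acetate
Product: 18 (1Z,3S,5E)-1-[(2R)-4-(bromomethyl)-5-oxo-2,5-dihydrofuran-2-yl]-8-hydroxy-2,6-dimethylocta-1,5-dien-3-yl acetate
Conditions: HF (48 % aq.), MeCN, 0 °C
Reagents that add atoms: none
Why: Acidic fluoride desilylation cleaves the primary silyl ether without any amine or base, so the allylic bromide, the acetate and the base-labile C6–H of the butenolide survive.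

Step 10
Reactants: 18 (1Z,3S,5E)-1-[(2R)-4-(bromomethyl)-5-oxo-2,5-dihydrofuran-2-yl]-8-hydroxy-2,6-dimethylocta-1,5-dien-3-yl acetate
Product: 19 (1Z,3S,5E)-1-[(2R)-4-(bromomethyl)-5-oxo-2,5-dihydrofuran-2-yl]-2,6-dimethyl-8-oxoocta-1,5-dien-3-yl acetate
Conditions: Dess–Martin periodinane, NaHCO3, CH2Cl2, 0 °C; used at once
Reagents that add atoms: none
Why: Buffered Dess–Martin oxidation gives the β,γ-unsaturated C8 aldehyde under neutral conditions that neither epimerise C6 nor displace the bromide.

Step 11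
Reactants: 19 (1Z,3S,5E)-1-[(2R)-4-(bromomethyl)-5-oxo-2,5-dihydrofuran-2-yl]-2,6-dimethyl-8-oxoocta-1,5-dien-3-yl acetate
Product: 21 (3S,6R,7R,8S)-3-acetoxy-8-hydroxygermacra-1(10)E,4Z,11(13)-trien-12,6-olide, via allylchromium dichloride 20 (not isolated)
Conditions: CrCl2 (8 eq), THF/DMF, rt, syringe-pump addition over 12 h, final 2 mM
Reagents that add atoms: none
Why: Proposed new method: two-electron reduction of the allylic C–Br bond by divalent chromium gives allylchromium 20, in which the butenolide β-carbon C7 (normally a Michael-acceptor site) is the nucleophilic γ-terminus and adds to the tethered C8 aldehyde (also an electrophilic carbon) through a chair six-membered transition state on the face anti to the C6 substituent (6,7-trans lactone) with the ring-fixed E-type allyl geometry giving the 7,8-anti relationship (7R,8S), while the double bond moves to the exocyclic C11=C13 position; the closest known reactions are the chromium-mediated allylation of aldehydes with 3-(bromomethyl)furan-2(5H)-one and the intramolecular Nozaki–Hiyama/Barbier macrocyclisations of 2-(bromomethyl)acrylates used for germacranolides.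

Step 12
Reactants: 21 (3S,6R,7R,8S)-3-acetoxy-8-hydroxygermacra-1(10)E,4Z,11(13)-trien-12,6-olide
Product: 22 (3S,6R,7R,8S)-3-acetoxy-8-(3-methylbutanoyloxy)germacra-1(10)E,4Z,11(13)-trien-12,6-olide
Conditions: isovaleryl chloride, pyridine, DMAP (cat.), CH2Cl2, 0 °C
Reagents that add atoms: isovaleryl chloride, CC(C)CC(Cl)=O
Why: Acylation of the secondary C8 alcohol with an acid chloride under weakly basic conditions proceeds with retention and is fast enough to avoid translactonisation to the 8,12-olide.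

Step 13
Reactants: 22 (3S,6R,7R,8S)-3-acetoxy-8-(3-methylbutanoyloxy)germacra-1(10)E,4Z,11(13)-trien-12,6-olide
Product: 23 (1R,3S,6R,7R,8S,10R)-3-acetoxy-1,10-epoxy-8-(3-methylbutanoyloxy)germacra-4Z,11(13)-dien-12,6-olide
Conditions: mCPBA, NaHCO3, CH2Cl2, 0 °C
Reagents that add atoms: meta-chloroperoxybenzoic acid, OOC(=O)c1cccc(Cl)c1
Why: Prilezhaev epoxidation attacks only the isolated electron-rich 1(10) alkene (the 4,5 alkene is deactivated by two allylic acyloxy groups and the 11,13 alkene is conjugated), the syn addition keeps the trans epoxide from the E alkene, and peripheral attack on the outer face of the ring should give (1R,10R), as in peracid epoxidations of related germacra-1(10),4-dienolides.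

**Compound list**

1 | tert-butyl(but-3-yn-1-yloxy)dimethylsilane | C#CCCO[Si](C)(C)C(C)(C)C | starting material
2 | ethylene oxide | C1CO1 | starting material
3 | (E)-{4-[(tert-butyldimethylsilyl)oxy]-2-methylbut-1-en-1-yl}dimethylalane | C[Al](C)/C=C(\C)CCO[Si](C)(C)C(C)(C)C | intermediate
4 | lithium butyl{(E)-4-[(tert-butyldimethylsilyl)oxy]-2-methylbut-1-en-1-yl}dimethylalanate | [Li+].CCCC[Al-](C)(C)/C=C(\C)CCO[Si](C)(C)C(C)(C)C | intermediate
5 | (E)-6-[(tert-butyldimethylsilyl)oxy]-4-methylhex-3-en-1-ol | OCC/C=C(\C)CCO[Si](C)(C)C(C)(C)C | intermediate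
6 | (E)-6-[(tert-butyldimethylsilyl)oxy]-4-methylhex-3-enal | O=CC/C=C(\C)CCO[Si](C)(C)C(C)(C)C | intermediate
7 | ethynyltrimethylsilane | C#C[Si](C)(C)C | starting material
8 | (3S,5E)-8-[(tert-butyldimethylsilyl)oxy]-6-methyl-1-(trimethylsilyl)oct-5-en-1-yn-3-ol | C[Si](C)(C)C#C[C@@H](O)C/C=C(\C)CCO[Si](C)(C)C(C)(C)C | intermediate
9 | (3S,5E)-8-[(tert-butyldimethylsilyl)oxy]-6-methyloct-5-en-1-yn-3-ol | C#C[C@@H](O)C/C=C(\C)CCO[Si](C)(C)C(C)(C)C | intermediate
10 | bromomagnesium alkoxide of (1Z,3S,5E)-1-(bromomagnesio)-8-[(tert-butyldimethylsilyl)oxy]-2,6-dimethylocta-1,5-dien-3-ol | Br[Mg]/C=C(/C)[C@@H](O[Mg]Br)C/C=C(\C)CCO[Si](C)(C)C(C)(C)C | intermediate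
11 | (1Z,3S,5E)-8-[(tert-butyldimethylsilyl)oxy]-1-iodo-2,6-dimethylocta-1,5-dien-3-ol | I/C=C(/C)[C@@H](O)C/C=C(\C)CCO[Si](C)(C)C(C)(C)C | intermediate
12 | (1Z,3S,5E)-8-[(tert-butyldimethylsilyl)oxy]-1-iodo-2,6-dimethylocta-1,5-dien-3-yl acetate | I/C=C(/C)[C@@H](OC(C)=O)C/C=C(\C)CCO[Si](C)(C)C(C)(C)C | intermediate
13 | acrolein | C=CC=O | starting material
14 | (3S,4Z,6S,8E)-11-[(tert-butyldimethylsilyl)oxy]-3-hydroxy-5,9-dimethylundeca-1,4,8-trien-6-yl acetate | C=C[C@H](O)/C=C(/C)[C@@H](OC(C)=O)C/C=C(\C)CCO[Si](C)(C)C(C)(C)C | intermediate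
15 | 2-(bromomethyl)acrylic acid | C=C(CBr)C(=O)O | starting material
16 | (3S,4Z,6S,8E)-6-acetoxy-11-[(tert-butyldimethylsilyl)oxy]-5,9-dimethylundeca-1,4,8-trien-3-yl 2-(bromomethyl)acrylate | C=C[C@H](OC(=O)C(=C)CBr)/C=C(/C)[C@@H](OC(C)=O)C/C=C(\C)CCO[Si](C)(C)C(C)(C)C | intermediate
17 | (1Z,3S,5E)-1-[(2R)-4-(bromomethyl)-5-oxo-2,5-dihydrofuran-2-yl]-8-[(tert-butyldimethylsilyl)oxy]-2,6-dimethylocta-1,5-dien-3-yl acetate | BrCC1=C[C@@H](/C=C(/C)[C@@H](OC(C)=O)C/C=C(\C)CCO[Si](C)(C)C(C)(C)C)OC1=O | intermediate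
18 | (1Z,3S,5E)-1-[(2R)-4-(bromomethyl)-5-oxo-2,5-dihydrofuran-2-yl]-8-hydroxy-2,6-dimethylocta-1,5-dien-3-yl acetate | BrCC1=C[C@@H](/C=C(/C)[C@@H](OC(C)=O)C/C=C(\C)CCO)OC1=O | intermediate
19 | (1Z,3S,5E)-1-[(2R)-4-(bromomethyl)-5-oxo-2,5-dihydrofuran-2-yl]-2,6-dimethyl-8-oxoocta-1,5-dien-3-yl acetate | BrCC1=C[C@@H](/C=C(/C)[C@@H](OC(C)=O)C/C=C(\C)CC=O)OC1=O | intermediate
20 | allylchromium dichloride from 19 (CrCl2 on the former CH2Br carbon) | Cl[Cr](Cl)CC1=C[C@@H](/C=C(/C)[C@@H](OC(C)=O)C/C=C(\C)CC=O)OC1=O | intermediate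
21 | (3S,6R,7R,8S)-3-acetoxy-8-hydroxygermacra-1(10)E,4Z,11(13)-trien-12,6-olide | C=C1C(=O)O[C@@H]2/C=C(/C)[C@@H](OC(C)=O)C/C=C(\C)C[C@H](O)[C@@H]12 | intermediate
22 | (3S,6R,7R,8S)-3-acetoxy-8-(3-methylbutanoyloxy)germacra-1(10)E,4Z,11(13)-trien-12,6-olide | C=C1C(=O)O[C@@H]2/C=C(/C)[C@@H](OC(C)=O)C/C=C(\C)C[C@H](OC(=O)CC(C)C)[C@@H]12 | intermediate
23 | (1R,3S,6R,7R,8S,10R)-3-acetoxy-1,10-epoxy-8-(3-methylbutanoyloxy)germacra-4Z,11(13)-dien-12,6-olide (CNP0157657.1) | C=C1C(=O)O[C@@H]2/C=C(/C)[C@@H](OC(C)=O)C[C@H]3O[C@]3(C)C[C@H](OC(=O)CC(C)C)[C@@H]12 | target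

**Step count and risks**

Total steps: 13. Longest linear sequence: 13 (fully linear from 1).

Three steps most likely to fail:

Step 11 (macrocyclisation). The ring closure may give oligomers or protonated material, or the wrong relative configuration at C7/C8 if the chair transition state cannot be reached inside the forming ring. The fallback keeps the same bond but replaces the reductive organochromium by a latent allylsilane nucleophile that is triggered by a Lewis acid through an open transition state. It sets out from 14 and returns at 21. Alcohol 14 is esterified (DCC, DMAP) with 2-[(trimethylsilyl)methyl]acrylic acid (from saponification of the commercial ethyl ester) to give the silylmethyl acrylate F1. Ring-closing metathesis with the same ruthenium catalyst gives the 3-(trimethylsilylmethyl)butenolide F2. Removal of the O-silyl group with HF in MeCN gives the primary alcohol F3, and Dess–Martin oxidation gives the aldehyde F4. F4 is then cyclised with BF3·OEt2 in CH2Cl2 at −78 °C under high dilution (intramolecular Hosomi–Sakurai allylation through C7), giving 21.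

Step 6 (C6 stereocontrol). Acrolein is a small aldehyde and the ligand-controlled selectivity may be low. The fallback replaces catalyst control in the C–C coupling by reagent control in a ketone reduction. It sets out from 12 and returns at 14. Unselective coupling of 12 with acrolein (CrCl2, catalytic NiCl2, DMSO) gives the C3-epimeric carbinol mixture F5. Dess–Martin oxidation gives the cross-conjugated dienone F6. Corey–Bakshi–Shibata reduction with (R)-Me-CBS and catecholborane at −78 °C (the Z-trisubstituted alkenyl group as the large substituent, vinyl as the small one) then gives 14.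

Step 13 (epoxide face). The peracid may attack the other face of the 1(10) alkene. The fallback delivers the oxygen to the opposite face by a two-step halohydrin route. It sets out from 22 and returns at 23. NBS in aqueous acetone forms the bromonium ion on the face the peracid prefers, and water opens it anti at the tertiary C10 to give the 1-bromo-10-hydroxy bromohydrin F7. K2CO3 in acetone then closes the epoxide with inversion at C1 to give 23.

Further compounds

F1 | step 11 | (3S,4Z,6S,8E)-6-acetoxy-11-[(tert-butyldimethylsilyl)oxy]-5,9-dimethylundeca-1,4,8-trien-3-yl 2-[(trimethylsilyl)methyl]acrylate | C=C[C@H](OC(=O)C(=C)C[Si](C)(C)C)/C=C(/C)[C@@H](OC(C)=O)C/C=C(\C)CCO[Si](C)(C)C(C)(C)C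
F2 | step 11 | (1Z,3S,5E)-8-[(tert-butyldimethylsilyl)oxy]-2,6-dimethyl-1-{(2R)-5-oxo-4-[(trimethylsilyl)methyl]-2,5-dihydrofuran-2-yl}octa-1,5-dien-3-yl acetate | C[Si](C)(C)CC1=C[C@@H](/C=C(/C)[C@@H](OC(C)=O)C/C=C(\C)CCO[Si](C)(C)C(C)(C)C)OC1=O
F3 | step 11 | (1Z,3S,5E)-8-hydroxy-2,6-dimethyl-1-{(2R)-5-oxo-4-[(trimethylsilyl)methyl]-2,5-dihydrofuran-2-yl}octa-1,5-dien-3-yl acetate | C[Si](C)(C)CC1=C[C@@H](/C=C(/C)[C@@H](OC(C)=O)C/C=C(\C)CCO)OC1=O
F4 | step 11 | (1Z,3S,5E)-2,6-dimethyl-8-oxo-1-{(2R)-5-oxo-4-[(trimethylsilyl)methyl]-2,5-dihydrofuran-2-yl}octa-1,5-dien-3-yl acetate | C[Si](C)(C)CC1=C[C@@H](/C=C(/C)[C@@H](OC(C)=O)C/C=C(\C)CC=O)OC1=O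
F5 | step 6 | (3RS,4Z,6S,8E)-11-[(tert-butyldimethylsilyl)oxy]-3-hydroxy-5,9-dimethylundeca-1,4,8-trien-6-yl acetate (C3-epimeric mixture) | C=CC(O)/C=C(/C)[C@@H](OC(C)=O)C/C=C(\C)CCO[Si](C)(C)C(C)(C)C
F6 | step 6 | (4Z,6S,8E)-11-[(tert-butyldimethylsilyl)oxy]-5,9-dimethyl-3-oxoundeca-1,4,8-trien-6-yl acetate | C=CC(=O)/C=C(/C)[C@@H](OC(C)=O)C/C=C(\C)CCO[Si](C)(C)C(C)(C)C
F7 | step 13 | 1-bromo-10-hydroxy bromohydrin of 22 (bromine on the face opposite to the epoxide oxygen of 23; 3S,6R,7R,8S) | C=C1C(=O)O[C@@H]2/C=C(/C)[C@@H](OC(C)=O)C[C@H](Br)[C@](C)(O)C[C@H](OC(=O)CC(C)C)[C@@H]12
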